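**Retrosynthetic overview**
- The target is a 2,2-dimethylchroman-4-one (benzene ring B fused to pyranone ring C) joined through a CH2 bridge at C8 to an isobutyryl methylphloroglucinol (ring A). All five phenols are carried as methyl ethers and freed last.
- The ring A ketone is cut by Friedel–Crafts acylation at the only aromatic C–H of the chromanone pentamethyl ether. The C4 carbonyl comes from Markovnikov hydration and oxidation of the C3=C4 alkene of a 2,2-dimethyl-2H-chromene.
- The strategy rests on ring C: the tertiary ether carbon C2 with its two methyls on O1 and the C4–C4a bond both derive from an aryl 1,1-dimethylpropargyl ether of the C8a oxygen. Its only unsubstituted ortho carbon is C4a, so a [3,3] shift followed by oxa-6π closure builds the pyran.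
- The propargyl ether comes from an ortho-benzylated phenol. The C8–CH2–C1' bridge is cut into an ortho-lithiated, MOM-protected 3,5-dimethoxy-4-methylphenol (from 2,6-dimethoxytoluene by C–H borylation/oxidation) and formylated 2,4,6-trimethoxytoluene.
- Ring order: rings A and B are bought as arenes; ring C is the only ring formed.

Key step: step 7

Assumption: the chromanone is numbered O1, C2, C3, C4, C4a, C5–C8, C8a and ring A carries primed locants with C1' on the bridge; the benzhydrol and the chroman-4-ol are racemates whose stereocentres are removed again, and the target is achiral.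

**Route**

Step 1
Reactants: 1 2,6-dimethoxytoluene
Product: 3 3,5-dimethoxy-4-methylphenol, via aryl pinacol boronate 2 (not isolated)
Conditions: [Ir(OMe)(cod)]2 (cat.), 4,4'-di-tert-butyl-2,2'-bipyridine (cat.), B2pin2 (1 equiv), THF, 80 °C; then KHSO5 (as 2KHSO5·KHSO4·K2SO4), acetone/H2O, rt, short contact time
Reagents that add atoms: bis(pinacolato)diboron, CC1(C)OB(OC1(C)C)B1OC(C)(C)C(C)(C)O1 (boryl group of 2 only); potassium peroxymonosulfate KHSO5, [K+].[O-]S(=O)(=O)OO (hydroxyl oxygen of 3)
Why: Iridium-catalysed C–H borylation is sterically controlled and should take the only ring C–H of 1 without an ortho substituent (para to the methyl), and oxidation of the aryl–boron bond then gives the phenol at the same carbon (C–H borylation/oxidation).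

Step 2
Reactants: 3 3,5-dimethoxy-4-methylphenol
Product: 4 1,3-dimethoxy-5-(methoxymethoxy)-2-methylbenzene
Conditions: MOMCl, i-Pr2NEt, CH2Cl2, 0 °C → rt
Reagents that add atoms: chloromethyl methyl ether, COCCl
Why: O-alkylation of the phenol (Williamson-type acetal ether formation) gives a group that survives butyllithium and directs ortho-lithiation.

Step 3
Reactants: 5 2,4,6-trimethoxytoluene
Product: 7 2,4,6-trimethoxy-3-methylbenzaldehyde, via iminium chloride 6 (not isolated)
Conditions: POCl3, DMF, 0 °C → rt; then H2O, 50 °C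
Reagents that add atoms: N,N-dimethylformamide, CN(C)C=O (formyl carbon); water, O (carbonyl oxygen); phosphoryl chloride, O=P(Cl)(Cl)Cl (chloride of 6 only)
Why: Vilsmeier–Haack formylation attacks one of the two equivalent free positions of 5, each flanked by two methoxy groups, and the iminium group formed deactivates the ring against a second attack.

Step 4
Reactants: 4 1,3-dimethoxy-5-(methoxymethoxy)-2-methylbenzene; 7 2,4,6-trimethoxy-3-methylbenzaldehyde
Product: 9 rac-[2,4-dimethoxy-6-(methoxymethoxy)-3-methylphenyl](2,4,6-trimethoxy-3-methylphenyl)methanol, via aryllithium 8 (not isolated)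
Conditions: n-BuLi, TMEDA, THF, 0 °C; then 7, −78 °C → rt; H2O
Reagents that add atoms: none
Why: Directed ortho-metalation occurs at one of the two equivalent carbons between the methoxymethoxy and a methoxy group, and the aryllithium adds 1,2 to the aldehyde; the carbinol stereocentre forms as a racemate and is removed in step 5.

Step 5
Reactants: 9 rac-[2,4-dimethoxy-6-(methoxymethoxy)-3-methylphenyl](2,4,6-trimethoxy-3-methylphenyl)methanol
Product: 11 3,5-dimethoxy-4-methyl-2-[(2,4,6-trimethoxy-3-methylphenyl)methyl]phenol, via methoxymethyl ether 10 (not isolated)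
Conditions: Et3SiH, TFA, CH2Cl2, 0 °C; concentrate; then MeOH, HCl (cat.), 45 °C
Reagents that add atoms: none
Why: Ionic hydrogenation, in which TFA ionises the doubly benzylic alcohol to a diarylmethyl cation stabilised by six ortho/para oxygens and the silane delivers hydride, followed by acid-catalysed transacetalisation in methanol, which removes the MOM group as dimethoxymethane and keeps the formaldehyde equivalent away from the electron-rich rings.

Step 6
Reactants: 11 3,5-dimethoxy-4-methyl-2-[(2,4,6-trimethoxy-3-methylphenyl)methyl]phenol; 12 3-chloro-3-methylbut-1-yne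
Product: 13 1,5-dimethoxy-2-methyl-3-[(2,4,6-trimethoxy-3-methylphenyl)methyl]-4-[(2-methylbut-3-yn-2-yl)oxy]benzene
Conditions: CuCl2·2H2O (cat.), DBU, MeCN, 0 °C
Reagents that add atoms: none
Why: Copper-catalysed O-propargylation, in which base and copper convert the tertiary propargylic chloride into a copper-stabilised propargyl cation equivalent that the phenoxide captures at the tertiary carbon, so the SN2 and elimination problems of a tertiary halide do not arise.

Step 7
Reactants: 13 1,5-dimethoxy-2-methyl-3-[(2,4,6-trimethoxy-3-methylphenyl)methyl]-4-[(2-methylbut-3-yn-2-yl)oxy]benzene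
Product: 17 5,7-dimethoxy-2,2,6-trimethyl-8-[(2,4,6-trimethoxy-3-methylphenyl)methyl]-2H-chromene, via allenyl dienone 14 (not isolated), via ortho-allenylphenol 15 (not isolated), via ortho-quinone methide 16 (not isolated)
Conditions: PhNEt2, 180 °C, Ar
Reagents that add atoms: none
Why: Aromatic propargyl Claisen rearrangement: a [3,3] sigmatropic shift moves the dimethylpropargyl unit from oxygen to the free ortho carbon (future C4a) as an allene and forms the C4–C4a bond in dienone 14, which enolises to ortho-allenylphenol 15, and a 1,5-hydrogen shift from the hydroxyl to the central allene carbon then gives the (Z)-ortho-quinone methide 16. Ring C closes from 16 by a thermal disrotatory six-electron oxa-electrocyclisation of the 1-oxatriene (O1=C8a, C4a=C4, C3=C2), which forms the O1–C2 bond at the gem-dimethyl carbon and restores aromatic ring B. The closest known reaction type is the thermal conversion of aryl 1,1-dimethylpropargyl ethers into 2,2-dimethyl-2H-chromenes. No stereocentre is present in 17; the one in 14 is lost on enolisation. The selectivity needed is the migration terminus, and the substrate secures it: a shift to the benzyl-bearing ortho carbon (future C8) gives a dienone with no hydrogen to lose that can only revert, and the para carbon carries a methyl group, so C4a is the only productive site. The neutral amine solvent, free of fluoride and strong base, should keep 15 on the six-membered chromene path and away from five-membered benzofuran closure.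

Step 8
Reactants: 17 5,7-dimethoxy-2,2,6-trimethyl-8-[(2,4,6-trimethoxy-3-methylphenyl)methyl]-2H-chromene
Product: 18 rac-5,7-dimethoxy-2,2,6-trimethyl-8-[(2,4,6-trimethoxy-3-methylphenyl)methyl]chroman-4-ol
Conditions: Co(acac)2 (cat.), PhSiH3, O2 (1 atm), THF/i-PrOH, rt
Reagents that add atoms: dioxygen, O=O
Why: Mukaiyama hydration, in which a cobalt hydride transfers a hydrogen atom to C3, the C4 radical is benzylic and stabilised by ring B, and its capture by O2 and reduction by the silane place the hydroxyl at C4; the C4 stereocentre forms as a racemate and is removed in step 9.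

Step 9
Reactants: 18 rac-5,7-dimethoxy-2,2,6-trimethyl-8-[(2,4,6-trimethoxy-3-methylphenyl)methyl]chroman-4-ol
Product: 19 5,7-dimethoxy-2,2,6-trimethyl-8-[(2,4,6-trimethoxy-3-methylphenyl)methyl]chroman-4-one
Conditions: Dess–Martin periodinane, pyridine, CH2Cl2, 0 °C → rt
Reagents that add atoms: none
Why: Dess–Martin oxidation of the secondary benzylic alcohol is non-acidic under pyridine buffering, so the ionisable 4-ol should not dehydrate back to the chromene, and the hypervalent iodine oxidant leaves the doubly benzylic CH2 bridge alone.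

Step 10
Reactants: 19 5,7-dimethoxy-2,2,6-trimethyl-8-[(2,4,6-trimethoxy-3-methylphenyl)methyl]chroman-4-one; 20 isobutyryl chloride
Product: 21 5,7-dimethoxy-2,2,6-trimethyl-8-{[2,4,6-trimethoxy-3-methyl-5-(2-methylpropanoyl)phenyl]methyl}chroman-4-one
Conditions: SnCl4, CH2Cl2, −20 °C → 0 °C
Reagents that add atoms: none
Why: Friedel–Crafts acylation, for which 19 offers a single aromatic C–H (ring A C5', between two methoxy groups and para to the third) while ring B is fully substituted and deactivated by the C4 carbonyl.

Step 11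
Reactants: 21 5,7-dimethoxy-2,2,6-trimethyl-8-{[2,4,6-trimethoxy-3-methyl-5-(2-methylpropanoyl)phenyl]methyl}chroman-4-one
Product: 22 5,7-dihydroxy-2,2,6-trimethyl-8-{[2,4,6-trihydroxy-3-methyl-5-(2-methylpropanoyl)phenyl]methyl}chroman-4-one
Conditions: BBr3 (excess), CH2Cl2, −78 °C → rt; then H2O
Reagents that add atoms: none
Why: Lewis-acid ether cleavage, in which BBr3 binds each methoxy oxygen and bromide removes the methyl group by SN2; the three methoxyls flanking the two carbonyls should go first with chelation help and excess reagent takes the remaining two, each of which is para to a carbonyl.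

**Compound list**
1 | 2,6-dimethoxytoluene | COc1cccc(OC)c1C | starting material
2 | 2-(3,5-dimethoxy-4-methylphenyl)-4,4,5,5-tetramethyl-1,3,2-dioxaborolane | COc1cc(B2OC(C)(C)C(C)(C)O2)cc(OC)c1C | intermediate (not isolated)
3 | 3,5-dimethoxy-4-methylphenol | COc1cc(O)cc(OC)c1C | intermediate
4 | 1,3-dimethoxy-5-(methoxymethoxy)-2-methylbenzene | COCOc1cc(OC)c(C)c(OC)c1 | intermediate
5 | 2,4,6-trimethoxytoluene | COc1cc(OC)c(C)c(OC)c1 | starting material
6 | N,N-dimethyl(2,4,6-trimethoxy-3-methylphenyl)methaniminium chloride | C[N+](C)=Cc1c(OC)cc(OC)c(C)c1OC.[Cl-] | intermediate (not isolated)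
7 | 2,4,6-trimethoxy-3-methylbenzaldehyde | O=Cc1c(OC)cc(OC)c(C)c1OC | intermediate
8 | [2,4-dimethoxy-6-(methoxymethoxy)-3-methylphenyl]lithium | [Li]c1c(OCOC)cc(OC)c(C)c1OC | intermediate (not isolated)
9 | rac-[2,4-dimethoxy-6-(methoxymethoxy)-3-methylphenyl](2,4,6-trimethoxy-3-methylphenyl)methanol | COCOc1cc(OC)c(C)c(OC)c1C(O)c1c(OC)cc(OC)c(C)c1OC | intermediate
10 | 1,5-dimethoxy-4-(methoxymethoxy)-2-methyl-3-[(2,4,6-trimethoxy-3-methylphenyl)methyl]benzene | COCOc1cc(OC)c(C)c(OC)c1Cc1c(OC)cc(OC)c(C)c1OC | intermediate (not isolated)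
11 | 3,5-dimethoxy-4-methyl-2-[(2,4,6-trimethoxy-3-methylphenyl)methyl]phenol | Oc1cc(OC)c(C)c(OC)c1Cc1c(OC)cc(OC)c(C)c1OC | intermediate
12 | 3-chloro-3-methylbut-1-yne | CC(C)(Cl)C#C | starting material
13 | 1,5-dimethoxy-2-methyl-3-[(2,4,6-trimethoxy-3-methylphenyl)methyl]-4-[(2-methylbut-3-yn-2-yl)oxy]benzene | C#CC(C)(C)Oc1cc(OC)c(C)c(OC)c1Cc1c(OC)c(C)c(OC)cc1OC | intermediate
14 | rac-3,5-dimethoxy-4-methyl-6-(3-methylbuta-1,2-dien-1-yl)-2-[(2,4,6-trimethoxy-3-methylphenyl)methyl]cyclohexa-2,4-dien-1-one | O=C1C(C=C=C(C)C)C(OC)=C(C)C(OC)=C1Cc1c(OC)c(C)c(OC)cc1OC | intermediate (not isolated)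
15 | 3,5-dimethoxy-4-methyl-2-(3-methylbuta-1,2-dien-1-yl)-6-[(2,4,6-trimethoxy-3-methylphenyl)methyl]phenol | Oc1c(C=C=C(C)C)c(OC)c(C)c(OC)c1Cc1c(OC)c(C)c(OC)cc1OC | intermediate (not isolated)
16 | (6Z)-3,5-dimethoxy-4-methyl-6-(3-methylbut-2-en-1-ylidene)-2-[(2,4,6-trimethoxy-3-methylphenyl)methyl]cyclohexa-2,4-dien-1-one | O=C1/C(=C\C=C(C)C)C(OC)=C(C)C(OC)=C1Cc1c(OC)c(C)c(OC)cc1OC | intermediate (not isolated)
17 | 5,7-dimethoxy-2,2,6-trimethyl-8-[(2,4,6-trimethoxy-3-methylphenyl)methyl]-2H-chromene | COc1cc(OC)c(Cc2c(OC)c(C)c(OC)c3c2OC(C)(C)C=C3)c(OC)c1C | intermediate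
18 | rac-5,7-dimethoxy-2,2,6-trimethyl-8-[(2,4,6-trimethoxy-3-methylphenyl)methyl]chroman-4-ol | COc1cc(OC)c(Cc2c(OC)c(C)c(OC)c3c2OC(C)(C)CC3O)c(OC)c1C | intermediate
19 | 5,7-dimethoxy-2,2,6-trimethyl-8-[(2,4,6-trimethoxy-3-methylphenyl)methyl]chroman-4-one | COc1cc(OC)c(Cc2c(OC)c(C)c(OC)c3c2OC(C)(C)CC3=O)c(OC)c1C | intermediate
20 | isobutyryl chloride | CC(C)C(Cl)=O | starting material
21 | 5,7-dimethoxy-2,2,6-trimethyl-8-{[2,4,6-trimethoxy-3-methyl-5-(2-methylpropanoyl)phenyl]methyl}chroman-4-one | COc1c(C(=O)C(C)C)c(OC)c(Cc2c(OC)c(C)c(OC)c3c2OC(C)(C)CC3=O)c(OC)c1C | intermediate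
22 | 5,7-dihydroxy-2,2,6-trimethyl-8-{[2,4,6-trihydroxy-3-methyl-5-(2-methylpropanoyl)phenyl]methyl}chroman-4-one | Cc1c(O)c(Cc2c(O)c(C)c(O)c3c2OC(C)(C)CC3=O)c(O)c(C(=O)C(C)C)c1O | target

**Step count**
Total: 11 steps. Longest linear sequence: 10 steps (steps 1, 2, 4–11 from 2,6-dimethoxytoluene); step 3 is the side branch.

**Steps most likely to fail**

1. Step 11 (global ether cleavage). The cleavage may stall in the crowded acyl ring A. Forcing it may cause loss or migration of the isobutyryl group, ipso-protonation with scission of the CH2 bridge, or opening of the pyranone at the tertiary O1–C2 ether with reclosure onto the C5 oxygen.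
   Fallback: this sets out from chromanone 19 and removes the methyl ethers before the acyl group is present. BBr3, CH2Cl2, −78 °C → rt should give 5,7-dihydroxy-2,2,6-trimethyl-8-[(2,4,6-trihydroxy-3-methylphenyl)methyl]chroman-4-one F1. The free methylphloroglucinol ring is then C-acylated at its single aromatic C–H with isobutyryl chloride 20 (AlCl3, PhNO2/CH2Cl2, rt → 50 °C; aryl esters formed first should rearrange under these Fries conditions). This comes back to the route at target 22.

2. Step 10 (Friedel–Crafts acylation). The Lewis acid may promote ipso attack at C1' and transfer or loss of the benzyl unit (retro-Friedel–Crafts scission of the bridge), and acylation at the position flanked by two methoxy groups may be slow.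
   Fallback: this sets out from chromanol 18 and uses anionic chemistry. n-BuLi (2.2 equiv), TMEDA, THF, −78 → 0 °C should deprotonate the hydroxyl and then the ring A C5'–H between two methoxy groups (directed ortho-metalation). N-Methoxy-N-methylisobutyramide (Weinreb ketone synthesis) should then give rac-1-{3-[(4-hydroxy-5,7-dimethoxy-2,2,6-trimethylchroman-8-yl)methyl]-2,4,6-trimethoxy-5-methylphenyl}-2-methylpropan-1-one F2. Dess–Martin oxidation as in step 9 comes back to the route at 21.

3. Step 8 (radical hydration). Hydrogen-atom transfer to the 1,2-disubstituted alkene next to the quaternary C2 may be slow, and peroxyl radicals may autoxidise the doubly benzylic CH2 bridge.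
   Fallback: this sets out from chromene 17 and uses ionic Markovnikov addition. Hg(OAc)2, THF/H2O, rt should give by anti oxymercuration (hydroxyl at benzylic C4, mercury at C3) rac-trans-{4-hydroxy-5,7-dimethoxy-2,2,6-trimethyl-8-[(2,4,6-trimethoxy-3-methylphenyl)methyl]chroman-3-yl}mercury acetate F3. NaBH4, aq. NaOH removes the mercury, and would also reduce any arylmercury formed on ring A, and comes back to the route at 18.

**Further compounds**
F1 | step 11 | 5,7-dihydroxy-2,2,6-trimethyl-8-[(2,4,6-trihydroxy-3-methylphenyl)methyl]chroman-4-one | Cc1c(O)cc(O)c(Cc2c(O)c(C)c(O)c3c2OC(C)(C)CC3=O)c1O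
F2 | step 10 | rac-1-{3-[(4-hydroxy-5,7-dimethoxy-2,2,6-trimethylchroman-8-yl)methyl]-2,4,6-trimethoxy-5-methylphenyl}-2-methylpropan-1-one | COc1c(C(=O)C(C)C)c(OC)c(Cc2c(OC)c(C)c(OC)c3c2OC(C)(C)CC3O)c(OC)c1C
F3 | step 8 | rac-trans-{4-hydroxy-5,7-dimethoxy-2,2,6-trimethyl-8-[(2,4,6-trimethoxy-3-methylphenyl)methyl]chroman-3-yl}mercury acetate | COc1cc(OC)c(Cc2c(OC)c(C)c(OC)c3c2OC(C)(C)[C@H]([Hg]OC(C)=O)[C@H]3O)c(OC)c1C
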